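**Retrosynthetic overview**

- The last skeletal bond made is C2–aryl of the flavanone (ring C to ring B). It is formed by a rhodium-catalysed asymmetric 1,4-addition of a ring B/D boronic acid to a 5,7-bis(MOM) chromone, which sets the only stereocentre (2S). Rings A/C come fused from commercial 5,7-dihydroxychromone.
- Ring D (the 2,2-dimethylpyran-4-one fused to ring B) is opened at O1–C2 and at C4–C4a to an aryl 3-methylbut-2-enoate, an isomer of the chromanone. In the forward sense this is a photo-Fries 1,3-acyl shift followed in the same flask by 6-endo oxa-Michael closure.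
- Enabling feature: on ring B the ring-D oxygen (on C8a) and the ketone carbon C4 (on C4a) are ortho. The carbon para to that oxygen (C6) is the link to ring C (held by Cl until the coupling), and the other ortho carbon (C8) bears the phenol oxygen. The migrating acyl group therefore has one landing site, and C2 carries two methyl groups, so the closure needs no stereocontrol.
- Ring order: ring D in step 2; the bond between ring B and ring C with the stereocentre in step 7; removal of all acetals last.

Key step: step 2

Remark: the sense of induction in step 7 is assigned by analogy with cyclic enones, where (S)-configured biaryl bisphosphines deliver the aryl group to the enone face that corresponds to 2S in a chromone. If the opposite sense were found, the (R)-ligand would be used and nothing else changes.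

**Step 1**
Reactants: 1 4-chloro-2-methoxyphenol; 2 3-methylbut-2-enoyl chloride
Product: 3 4-chloro-2-methoxyphenyl 3-methylbut-2-enoate
Conditions: NaH (1.05 equiv), THF, 0 °C; then 2 (1.1 equiv), 0 °C to rt
Reagents that add atoms: none
Why: O-acylation of the preformed sodium phenoxide (nucleophilic acyl substitution) should be clean, and the absence of an amine base avoids the vinylketene pathway that would move the double bond out of conjugation.

**Step 2**
Reactants: 3 4-chloro-2-methoxyphenyl 3-methylbut-2-enoate
Product: 5 6-chloro-8-methoxy-2,2-dimethylchroman-4-one, via ortho-acyl phenol 4 (not isolated)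
Conditions: hν (254 nm, low-pressure Hg lamp, quartz or FEP flow coil), degassed cyclohexane (0.01 M), 20 °C; then DBU (0.2 equiv) added to the photolysate, 25 °C, dark
Reagents that add atoms: none
Why: Excitation of the aryl ester cleaves the ArO–C(=O) bond from the singlet state; the solvent-caged aryloxyl/3-methylbut-2-enoyl radical pair recombines at the free ortho carbon and the dienone tautomerises to ortho-acyl phenol 4 (the C4–C4a bond), which on addition of catalytic DBU closes ring D by 6-endo-trig oxa-Michael addition of the phenoxide to the β,β-dimethyl enone (the O1–C2 bond). The closest known reaction type is the photo-Fries rearrangement of aryl 3-methylbut-2-enoates with base-mediated cyclisation in the same pot to 2,2-dimethylchroman-4-ones. No stereocentre is formed, because the new sp3 carbon carries two methyl groups. The step needs ortho selectivity over para recombination and over cage escape: the para carbon carries chlorine and the second ortho carbon carries methoxy, so only one carbon can rearomatise after acyl transfer, and the non-polar solvent keeps the pair caged. The conjugated acyl radical resists decarbonylation, O–acyl cleavage from the singlet state should outrun C–Cl homolysis from the triplet state in a solvent without hydrogen bonding, and 4 is shielded from further photochemistry by excited-state proton transfer, while photolabile 5 forms only after the lamp is off.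

**Step 3**
Reactants: 5 6-chloro-8-methoxy-2,2-dimethylchroman-4-one
Product: 6 6-chloro-8-hydroxy-2,2-dimethylchroman-4-one
Conditions: BBr3 (2.5 equiv), CH2Cl2, −78 to 0 °C; H2O quench, aq. NaHCO3 wash
Reagents that add atoms: none
Why: Lewis acid-mediated aryl methyl ether cleavage, in which BBr3 binds the methoxy oxygen and bromide removes the methyl group by SN2, should leave the aryl chloride and ketone untouched, and any ring D opened by the Lewis acid would re-close by oxa-Michael addition during the mildly basic wash.

**Step 4**
Reactants: 6 6-chloro-8-hydroxy-2,2-dimethylchroman-4-one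
Product: 7 6-chloro-8-(methoxymethoxy)-2,2-dimethylchroman-4-one
Conditions: NaH (1.05 equiv), DMF, 0 °C; MOMCl (1.2 equiv), 0 °C to rt
Reagents that add atoms: chloromethyl methyl ether (MOMCl), COCCl
Why: Williamson-type O-alkylation of the phenoxide (far more acidic than the ketone α-protons) with the reactive α-chloro ether installs the acetal group that matches the protection chosen for ring A.

**Step 5**
Reactants: 7 6-chloro-8-(methoxymethoxy)-2,2-dimethylchroman-4-one
Product: 8 [8-(methoxymethoxy)-2,2-dimethyl-4-oxochroman-6-yl]boronic acid
Conditions: B2(OH)4 (2 equiv), chloro(XPhos)[2-(2'-amino-1,1'-biphenyl)]palladium (1 mol %), XPhos (2-dicyclohexylphosphino-2',4',6'-triisopropylbiphenyl, 2 mol %), KOAc (3 equiv), EtOH, 80 °C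
Reagents that add atoms: tetrahydroxydiboron, OB(O)B(O)O
Why: Miyaura-type borylation of an aryl chloride, with oxidative addition of the C–Cl bond to XPhos-ligated zerovalent palladium, acetate-assisted transmetallation from the diboron reagent and reductive elimination, should give the boronic acid directly with the ketone and acetal inert.

**Step 6**
Reactants: 9 5,7-dihydroxy-4H-chromen-4-one
Product: 10 5,7-bis(methoxymethoxy)-4H-chromen-4-one
Conditions: NaH (2.4 equiv), DMF, 0 °C; MOMCl (2.5 equiv), 0 °C to rt
Reagents that add atoms: chloromethyl methyl ether (MOMCl), COCCl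
Why: Double O-alkylation of the bis-phenoxide should protect both oxygens, because the strong base breaks the hydrogen bond between the C5 hydroxyl and the carbonyl, and this removes acidic protons from the acceptor before step 7.

**Step 7**
Reactants: 8 [8-(methoxymethoxy)-2,2-dimethyl-4-oxochroman-6-yl]boronic acid (1.5 equiv); 10 5,7-bis(methoxymethoxy)-4H-chromen-4-one
Product: 11 (2S)-5,7-bis(methoxymethoxy)-2-[8-(methoxymethoxy)-2,2-dimethyl-4-oxochroman-6-yl]chroman-4-one
Conditions: [Rh(OH)(cod)]2 (1.5 mol %), (S)-MeO-F12-BIPHEP [(S)-2,2'-bis(bis(3,4,5-trifluorophenyl)phosphino)-6,6'-dimethoxy-1,1'-biphenyl, 3.3 mol %], toluene/H2O 10:1, 25 °C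
Reagents that add atoms: none
Why: Hayashi–Miyaura asymmetric 1,4-addition, in which the aryl group passes from boron to the hydroxorhodium complex, the chromone C2=C3 bond inserts into the aryl–rhodium bond on the enantioface selected by the (S)-bisphosphine (setting C2 as S) and water releases the ketone, should run at room temperature with this electron-poor ligand, which suppresses 1,2-addition to either ketone and base-mediated opening of ring C.

**Step 8**
Reactants: 11 (2S)-5,7-bis(methoxymethoxy)-2-[8-(methoxymethoxy)-2,2-dimethyl-4-oxochroman-6-yl]chroman-4-one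
Product: 12 (2S)-5,7-dihydroxy-2-(8-hydroxy-2,2-dimethyl-4-oxochroman-6-yl)chroman-4-one
Conditions: HCl (1.25 M in MeOH), 45 °C
Reagents that add atoms: none
Why: Acid-catalysed acetal exchange with methanol should remove the three MOM groups while both ketones, the tertiary ether of ring D and the C2 stereocentre stay intact, since opening of ring C to the chalcone is promoted by base and not by dilute acid at this temperature.

**Compound list**

1 | 4-chloro-2-methoxyphenol | COc1cc(Cl)ccc1O | starting material
2 | 3-methylbut-2-enoyl chloride | CC(C)=CC(=O)Cl | starting material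
3 | 4-chloro-2-methoxyphenyl 3-methylbut-2-enoate | COc1cc(Cl)ccc1OC(=O)C=C(C)C | intermediate
4 | 1-(5-chloro-2-hydroxy-3-methoxyphenyl)-3-methylbut-2-en-1-one (ortho-acyl phenol, not isolated) | COc1cc(Cl)cc(C(=O)C=C(C)C)c1O | intermediate
5 | 6-chloro-8-methoxy-2,2-dimethylchroman-4-one | COc1cc(Cl)cc2c1OC(C)(C)CC2=O | intermediate
6 | 6-chloro-8-hydroxy-2,2-dimethylchroman-4-one | Oc1cc(Cl)cc2c1OC(C)(C)CC2=O | intermediate
7 | 6-chloro-8-(methoxymethoxy)-2,2-dimethylchroman-4-one | COCOc1cc(Cl)cc2c1OC(C)(C)CC2=O | intermediate
8 | [8-(methoxymethoxy)-2,2-dimethyl-4-oxochroman-6-yl]boronic acid | COCOc1cc(B(O)O)cc2c1OC(C)(C)CC2=O | intermediate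
9 | 5,7-dihydroxy-4H-chromen-4-one | O=c1ccoc2cc(O)cc(O)c12 | starting material
10 | 5,7-bis(methoxymethoxy)-4H-chromen-4-one | O=c1ccoc2cc(OCOC)cc(OCOC)c12 | intermediate
11 | (2S)-5,7-bis(methoxymethoxy)-2-[8-(methoxymethoxy)-2,2-dimethyl-4-oxochroman-6-yl]chroman-4-one | CC1(C)CC(=O)c2cc([C@@H]3CC(=O)c4c(OCOC)cc(OCOC)cc4O3)cc(OCOC)c2O1 | intermediate
12 | (2S)-5,7-dihydroxy-2-(8-hydroxy-2,2-dimethyl-4-oxochroman-6-yl)chroman-4-one (CNP0303522.1) | CC1(C)CC(=O)c2cc([C@@H]3CC(=O)c4c(O)cc(O)cc4O3)cc(O)c2O1 | target

**Step count**

Total steps: 8. Longest linear sequence: 7 (steps 1, 2, 3, 4, 5, 7, 8); step 6 is the one-step side branch.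

**Steps most likely to fail**

Step 2. Three processes may defeat it: photochemical loss of chlorine through the triplet state, escape of the radical pair from the solvent cage back to the phenol, and stalling of conversion as the accumulating products absorb the light. The fallback sets out from 1 and comes back at 5, and it builds ring D through other bonds (C2–C3 and O1–C2). Compound 1 would be acetylated (Ac2O, catalytic H2SO4) to 4-chloro-2-methoxyphenyl acetate F1. A thermal Fries rearrangement with TiCl4 (1,2-dichloroethane, 80 °C), which can only go ortho because the para position is blocked, should give 1-(5-chloro-2-hydroxy-3-methoxyphenyl)ethan-1-one F2. Kabbe condensation of F2 with acetone (pyrrolidine, MeOH, reflux; enamine aldol condensation followed by oxa-Michael closure) should then give 5.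

Step 7. The insertion of the electron-rich 5-alkoxy chromone may be sluggish, protodeboronation of the boronic acid may compete, and facial selectivity may be insufficient. The fallback sets out from 8 and 10 and comes back at 11, replacing catalyst control by resolution. A 1,4-addition with phosphine-free [Rh(OH)(cod)]2 (dioxane/H2O, 40 °C), the more active achiral diene complex, should give racemic 5,7-bis(methoxymethoxy)-2-[8-(methoxymethoxy)-2,2-dimethyl-4-oxochroman-6-yl]chroman-4-one F3. Preparative chromatography on a cellulose tris(3,5-dimethylphenylcarbamate) stationary phase would separate 11 from the (2R)-enantiomer, (2R)-5,7-bis(methoxymethoxy)-2-[8-(methoxymethoxy)-2,2-dimethyl-4-oxochroman-6-yl]chroman-4-one F4. F4 could be returned to the racemate by mild base through reversible opening of ring C and resolved again.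

Step 8. Cleavage of the C7 and C8 acetals may be incomplete, or forcing the acid may erode the C2 configuration through reversible opening of ring C. The fallback sets out from 6 and 9 and comes back at 12, exchanging acid-labile acetals for benzyl ethers that are removed under neutral conditions.
- Compound 6 would be benzylated (BnBr, K2CO3, DMF) to 8-(benzyloxy)-6-chloro-2,2-dimethylchroman-4-one F5.
- F5 would be borylated under the conditions of step 5 to [8-(benzyloxy)-2,2-dimethyl-4-oxochroman-6-yl]boronic acid F6.
- Compound 9 would be benzylated (BnBr, K2CO3, DMF, 60 °C) to 5,7-bis(benzyloxy)-4H-chromen-4-one F7.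
- F6 and F7 under the conditions of step 7 should give (2S)-5,7-bis(benzyloxy)-2-[8-(benzyloxy)-2,2-dimethyl-4-oxochroman-6-yl]chroman-4-one F8.
- Hydrogenolysis of F8 (H2 1 atm, Pd/C, EtOAc/MeOH, rt) should give 12.

**Further compounds**

F1 | step 2 | 4-chloro-2-methoxyphenyl acetate | COc1cc(Cl)ccc1OC(C)=O
F2 | step 2 | 1-(5-chloro-2-hydroxy-3-methoxyphenyl)ethan-1-one | COc1cc(Cl)cc(C(C)=O)c1O
F3 | step 7 | racemic 5,7-bis(methoxymethoxy)-2-[8-(methoxymethoxy)-2,2-dimethyl-4-oxochroman-6-yl]chroman-4-one | CC1(C)CC(=O)c2cc(C3CC(=O)c4c(OCOC)cc(OCOC)cc4O3)cc(OCOC)c2O1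
F4 | step 7 | (2R)-5,7-bis(methoxymethoxy)-2-[8-(methoxymethoxy)-2,2-dimethyl-4-oxochroman-6-yl]chroman-4-one | CC1(C)CC(=O)c2cc([C@H]3CC(=O)c4c(OCOC)cc(OCOC)cc4O3)cc(OCOC)c2O1
F5 | step 8 | 8-(benzyloxy)-6-chloro-2,2-dimethylchroman-4-one | CC1(C)CC(=O)c2cc(Cl)cc(OCc3ccccc3)c2O1
F6 | step 8 | [8-(benzyloxy)-2,2-dimethyl-4-oxochroman-6-yl]boronic acid | CC1(C)CC(=O)c2cc(B(O)O)cc(OCc3ccccc3)c2O1
F7 | step 8 | 5,7-bis(benzyloxy)-4H-chromen-4-one | O=c1ccoc2cc(OCc3ccccc3)cc(OCc3ccccc3)c12
F8 | step 8 | (2S)-5,7-bis(benzyloxy)-2-[8-(benzyloxy)-2,2-dimethyl-4-oxochroman-6-yl]chroman-4-one | CC1(C)CC(=O)c2cc([C@@H]3CC(=O)c4c(OCc5ccccc5)cc(OCc5ccccc5)cc4O3)cc(OCc5ccccc5)c2O1
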